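**Plan**

Positions follow daucane numbering: C1 quaternary methyl carbon, C2, C3, C4 isopropyl carbon, C5 carbinol carbon, C6, C7 ester carbon, C8(Me)=C9, C10.
Retrosynthesis: cut the C7–O ester bond, take the C7 oxygen and the C8=C9 alkene back to a C7=C8 alkene, take the isopropyl group back to a C4 methyl ester, then cut C1–C2 and C4–C5 of the cyclopentane in one operation.
Enabling feature: the five-membered ring joins the seven-membered ring through two adjacent fully substituted carbons, C1 carrying methyl and C5 carrying oxygen. This is what a three-carbon vinylcarbenoid unit leaves behind when it adds across a tetrasubstituted C1=C5 silyl enol ether.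
Forward: the seven-membered ring is made first (Birch reduction and one-carbon ring expansion of 4-methylanisole), the cyclopentene is annulated in step 7, then the ester becomes isopropyl and the C7=C8 alkene becomes the C7 carbinol with the C8=C9 alkene.
Stereochemistry: C1 and C5 come from the chiral dirhodium carboxylate and the same-face [3+2] closure (methyl and oxygen cis). C4 comes from equilibration of the ester to the face of the C5 hydroxyl. C7 comes from hydroxyl-directed hydride delivery (oxygen trans to the C5 hydroxyl).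

Key step: step 7

Assumption: the sense of asymmetric induction of the dirhodium catalyst in step 7 cannot be predicted with confidence. The route is written for the catalyst enantiomer that gives (3aR,8aS)-11.

**Route**

Step 1
Reactants: 1 4-methylanisole
Product: 2 1-methoxy-4-methylcyclohexa-1,4-diene
Conditions: Li, NH3 (l), t-BuOH, THF, −78 → −33 °C
Reagents that add atoms: none
Why: Birch reduction of the donor-substituted arene leaves both donors (OMe, Me) on the residual double bonds and gives the unconjugated 1,4-diene; no stereocentre is formed.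

Step 2
Reactants: 2 1-methoxy-4-methylcyclohexa-1,4-diene, 3 1,1-dichloroethane
Product: 5 2,5-dimethylcyclohepta-2,5-dien-1-one, via chloro(methyl)cyclopropane adduct 4 (not isolated)
Conditions: n-BuLi, Et2O, −40 → −20 °C; then NaHCO3, dioxane–H2O, 80 °C
Reagents that add atoms: water, O
Why: The chloro(methyl)carbenoid cyclopropanates the more electron-rich enol ether double bond, and methoxy-assisted electrocyclic opening of the cyclopropyl chloride followed by hydrolysis of the oxocarbenium ion gives the ring-expanded 2-methyl enone (carbene ring expansion); no stereocentre remains.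

Step 3
Reactants: 5 2,5-dimethylcyclohepta-2,5-dien-1-one
Product: 6 tert-butyl[(2,5-dimethylcyclohepta-1,5-dien-1-yl)oxy]dimethylsilane
Conditions: t-BuMe2SiH, RhCl(PPh3)3 (1 mol %), PhH, 60 °C
Reagents that add atoms: tert-butyldimethylsilane, C[SiH](C)C(C)(C)C
Why: Rhodium-catalysed 1,4-hydrosilylation of the enone with a monohydrosilane gives the tetrasubstituted C1=C5 silyl enol ether regiospecifically, without a free enolate that could drift toward C6, and leaves the isolated trisubstituted alkene untouched.

Step 4
Reactants: 7 methyl acetoacetate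
Product: 8 methyl 2-diazo-3-oxobutanoate
Conditions: 4-acetamidobenzenesulfonyl azide, Et3N, MeCN, 0 °C → rt
Reagents that add atoms: 4-acetamidobenzenesulfonyl azide, CC(=O)Nc1ccc(cc1)S(=O)(=O)N=[N+]=[N-]
Why: Regitz diazo transfer to the active methylene of a β-keto ester.

Step 5
Reactants: 8 methyl 2-diazo-3-oxobutanoate
Product: 9 methyl 2-diazo-3-hydroxybutanoate (racemic)
Conditions: NaBH4, MeOH, 0 °C
Reagents that add atoms: none
Why: Borohydride reduction takes the ketone of the α-diazo-β-keto ester chemoselectively; the diazo group and ester survive, and the carbinol centre is lost in step 6.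

Step 6
Reactants: 9 methyl 2-diazo-3-hydroxybutanoate
Product: 10 methyl 2-diazobut-3-enoate
Conditions: POCl3, Et3N, CH2Cl2, 0 °C → rt; kept cold and used at once
Reagents that add atoms: none
Why: Dehydration through the dichlorophosphate and amine-induced elimination is the standard way to unsubstituted vinyldiazoacetates; the product is used immediately because it cyclises to a pyrazole on standing.

Step 7
Reactants: 6 tert-butyl[(2,5-dimethylcyclohepta-1,5-dien-1-yl)oxy]dimethylsilane, 10 methyl 2-diazobut-3-enoate
Product: 11 methyl (3aR,8aS)-3a-[(tert-butyldimethylsilyl)oxy]-6,8a-dimethyl-1,3a,4,7,8,8a-hexahydroazulene-3-carboxylate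
Conditions: the appropriate enantiomer of Rh2(PTAD)4 [dirhodium tetrakis((1-adamantyl)(N-phthalimido)acetate)] (1 mol %), CH2Cl2, −40 → 0 °C, 10 (2 equiv) added over 3 h
Reagents that add atoms: none
Why: Proposed new method: the dirhodium catalyst (divalent rhodium) releases N2 from 10 to give an electrophilic rhodium vinylcarbenoid whose unsubstituted terminal carbon is attacked by nucleophilic C1 of 6 (C1–C2), and the resulting vinylrhodium carbon C4 then closes on the C5 silyloxocarbenium ion (C4–C5) with release of the catalyst. The closest known reaction is the formal [3+2] annulation of rhodium vinylcarbenoids with vinyl ethers through the vinylogous pathway, which is established for less substituted enol ethers but not for a tetrasubstituted cyclic silyl enol ether or for enantiocontrol of two adjacent quaternary centres. The cyclopentene closes in a 5-exo-trig mode onto the exocyclic C5=O+ bond. C1 is set in the first C–C bond formation, where the chiral carboxylate ligands choose the enantioface of the enol ether; C5 follows from C1 because the three-atom tether can only reach the face of the oxocarbenium ion from which it started, so methyl and silyloxy end up cis. The step needs vinylogous attack to win over cyclopropanation at the carbenoid carbon, over C–H insertion at the doubly allylic C6 methylene and over silyl transfer; the hindered tetrasubstituted enol ether, the unsubstituted vinyl terminus, the polar non-coordinating solvent and the robust tert-butyldimethylsilyl group are chosen to secure this.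

Step 8
Reactants: 11 methyl (3aR,8aS)-3a-[(tert-butyldimethylsilyl)oxy]-6,8a-dimethyl-1,3a,4,7,8,8a-hexahydroazulene-3-carboxylate
Product: 12 methyl (3aR,8aS)-3a-hydroxy-6,8a-dimethyl-1,3a,4,7,8,8a-hexahydroazulene-3-carboxylate
Conditions: Bu4NF, THF, rt → 50 °C
Reagents that add atoms: none
Why: Fluoride desilylation of the tertiary silyl ether; the alkoxide sits next to a vinylic carbon and cannot fragment, and no stereocentre is touched.

Step 9
Reactants: 12 methyl (3aR,8aS)-3a-hydroxy-6,8a-dimethyl-1,3a,4,7,8,8a-hexahydroazulene-3-carboxylate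
Product: 14 methyl (3S,3aS,8aR)-3a-hydroxy-6,8a-dimethyl-1,2,3,3a,4,7,8,8a-octahydroazulene-3-carboxylate (ester cis to the C5 hydroxyl), via C4-epimeric hydroxy ester 13 (not isolated)
Conditions: Mg, MeOH, 0 °C → rt; then NaOMe (cat.), MeOH, 40 °C
Reagents that add atoms: none
Why: Dissolving-metal conjugate reduction (Mg/MeOH) saturates only the enoate, and C4 is then set under thermodynamic control by methoxide epimerisation, the ester preferring the convex face cis to the C5 hydroxyl (hydrogen bond or magnesium chelate, trans to the C6 methylene).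

Step 10
Reactants: 14 methyl (3S,3aS,8aR)-3a-hydroxy-6,8a-dimethyl-1,2,3,3a,4,7,8,8a-octahydroazulene-3-carboxylate
Product: 16 1-[(3S,3aS,8aR)-3a-hydroxy-6,8a-dimethyl-1,2,3,3a,4,7,8,8a-octahydroazulen-3-yl]ethan-1-one, via Weinreb amide 15 (not isolated)
Conditions: MeNHOMe·HCl, i-PrMgCl, THF, −20 °C; then MeMgBr, 0 °C → rt
Reagents that add atoms: methylmagnesium bromide, C[Mg]Br; N,O-dimethylhydroxylamine hydrochloride, CNOC.Cl (atoms carried by intermediate 15 only)
Why: One-pot Weinreb ketone synthesis: the magnesium amide converts the ester into the N-methoxy-N-methylamide and the Grignard reagent adds once because the chelated adduct holds until quench; C4 is not touched.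

Step 11
Reactants: 16 1-[(3S,3aS,8aR)-3a-hydroxy-6,8a-dimethyl-1,2,3,3a,4,7,8,8a-octahydroazulen-3-yl]ethan-1-one
Product: 17 (3R,3aS,8aR)-6,8a-dimethyl-3-(prop-1-en-2-yl)-2,3,4,7,8,8a-hexahydro-1H-azulen-3a-ol
Conditions: Zn, CH2Br2, TiCl4, THF; then 16, CH2Cl2, 0 °C → rt
Reagents that add atoms: dibromomethane, BrCBr
Why: Takai–Lombardo methylenation uses a non-basic gem-dimetallic reagent, so neither retro-aldol cleavage of the β-hydroxy ketone nor C4 epimerisation is expected, and the free hydroxyl is tolerated.

Step 12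
Reactants: 17 (3R,3aS,8aR)-6,8a-dimethyl-3-(prop-1-en-2-yl)-2,3,4,7,8,8a-hexahydro-1H-azulen-3a-ol
Product: 18 (3R,3aS,8aR)-6,8a-dimethyl-3-(propan-2-yl)-2,3,4,7,8,8a-hexahydro-1H-azulen-3a-ol
Conditions: H2 (1 atm), RhCl(PPh3)3 (5 mol %), PhH–EtOH, rt
Reagents that add atoms: none
Why: Homogeneous hydrogenation with RhCl(PPh3)3 reduces the 1,1-disubstituted isopropenyl alkene far faster than the trisubstituted ring alkene; no stereocentre is formed.

Step 13
Reactants: 18 (3R,3aS,8aR)-6,8a-dimethyl-3-(propan-2-yl)-2,3,4,7,8,8a-hexahydro-1H-azulen-3a-ol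
Product: 20 (3R,3aS,8aS)-6,8a-dimethyl-3-(propan-2-yl)decahydroazulene-3a,5-diol (C7/C8 diastereomer mixture), via C7 alkylborane 19 (not isolated)
Conditions: BH3·THF (3 equiv), THF, 0 °C → rt; then NaOH, H2O2, 0 °C → rt
Reagents that add atoms: hydrogen peroxide, OO; borane–tetrahydrofuran, B.C1CCOC1 (boron carried by intermediate 19 only)
Why: Hydroboration–oxidation puts boron, then oxygen, on the less substituted C7; the C7 and C8 centres formed here are erased in steps 14 and 15, so facial selectivity does not matter.

Step 14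
Reactants: 20 (3R,3aS,8aS)-6,8a-dimethyl-3-(propan-2-yl)decahydroazulene-3a,5-diol
Product: 21 (3R,3aS,8aR)-3a-hydroxy-6,8a-dimethyl-3-(propan-2-yl)octahydroazulen-5(1H)-one (C8 epimer mixture)
Conditions: Dess–Martin periodinane, NaHCO3, CH2Cl2, rt
Reagents that add atoms: none
Why: Dess–Martin oxidation converts the secondary C7 alcohol under buffered, non-basic conditions, so the tertiary β-hydroxy ketone neither dehydrates nor undergoes retro-aldol ring opening.

Step 15
Reactants: 21 (3R,3aS,8aR)-3a-hydroxy-6,8a-dimethyl-3-(propan-2-yl)octahydroazulen-5(1H)-one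
Product: 22 (3R,3aS,8aR)-3a-hydroxy-6,8a-dimethyl-3-(propan-2-yl)-2,3,3a,4,8,8a-hexahydroazulen-5(1H)-one
Conditions: IBX, DMSO–PhF, 65 °C
Reagents that add atoms: none
Why: IBX dehydrogenation of the ketone through its more substituted enol can only desaturate C8–C9 because C5 carries no hydrogen, and both C8 epimers converge on the one enone.

Step 16
Reactants: 22 (3R,3aS,8aR)-3a-hydroxy-6,8a-dimethyl-3-(propan-2-yl)-2,3,3a,4,8,8a-hexahydroazulen-5(1H)-one
Product: 23 (3R,3aS,5R,8aR)-6,8a-dimethyl-3-(propan-2-yl)-2,3,4,5,8,8a-hexahydro-1H-azulene-3a,5-diol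
Conditions: Me4NBH(OAc)3, MeCN–AcOH (1:1), −30 → 0 °C
Reagents that add atoms: none
Why: Evans–Saksena hydroxyl-directed reduction: the C5 hydroxyl binds boron and delivers hydride to its own face of the C7 carbonyl, so the new C7 hydroxyl is trans (1,3-anti) to the C5 hydroxyl, and the weak hydride leaves the C8=C9 bond alone.

Step 17
Reactants: 23 (3R,3aS,5R,8aR)-6,8a-dimethyl-3-(propan-2-yl)-2,3,4,5,8,8a-hexahydro-1H-azulene-3a,5-diol, 24 3,4-dimethoxybenzoyl chloride
Product: 25 (3R,3aS,5R,8aR)-3a-hydroxy-6,8a-dimethyl-3-(propan-2-yl)-1,2,3,3a,4,5,8,8a-octahydroazulen-5-yl 3,4-dimethoxybenzoate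
Conditions: Et3N, DMAP (cat.), CH2Cl2, 0 °C → rt
Reagents that add atoms: none
Why: DMAP-catalysed acylation esterifies the secondary allylic C7 alcohol with retention, while the tertiary C5 hydroxyl, flanked by two fully substituted carbons, does not react.

**Compound list**

1 | 4-methylanisole | COc1ccc(C)cc1 | starting material
2 | 1-methoxy-4-methylcyclohexa-1,4-diene | COC1=CCC(C)=CC1 | intermediate
3 | 1,1-dichloroethane | CC(Cl)Cl | starting material
4 | 7-chloro-1-methoxy-4,7-dimethylbicyclo[4.1.0]hept-3-ene (racemic, C7 epimers) | COC12CC=C(C)CC1C2(C)Cl | intermediate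
5 | 2,5-dimethylcyclohepta-2,5-dien-1-one | CC1=CCC(C)=CCC1=O | intermediate
6 | tert-butyl[(2,5-dimethylcyclohepta-1,5-dien-1-yl)oxy]dimethylsilane | CC1=CCC(O[Si](C)(C)C(C)(C)C)=C(C)CC1 | intermediate
7 | methyl acetoacetate | COC(=O)CC(C)=O | starting material
8 | methyl 2-diazo-3-oxobutanoate | COC(=O)C(=[N+]=[N-])C(C)=O | intermediate
9 | methyl 2-diazo-3-hydroxybutanoate (racemic) | COC(=O)C(=[N+]=[N-])C(C)O | intermediate
10 | methyl 2-diazobut-3-enoate | C=CC(=[N+]=[N-])C(=O)OC | intermediate
11 | methyl (3aR,8aS)-3a-[(tert-butyldimethylsilyl)oxy]-6,8a-dimethyl-1,3a,4,7,8,8a-hexahydroazulene-3-carboxylate | COC(=O)C1=CC[C@]2(C)CCC(C)=CC[C@]12O[Si](C)(C)C(C)(C)C | intermediate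
12 | methyl (3aR,8aS)-3a-hydroxy-6,8a-dimethyl-1,3a,4,7,8,8a-hexahydroazulene-3-carboxylate | COC(=O)C1=CC[C@]2(C)CCC(C)=CC[C@]12O | intermediate
13 | methyl (3R,3aS,8aR)-3a-hydroxy-6,8a-dimethyl-1,2,3,3a,4,7,8,8a-octahydroazulene-3-carboxylate (ester trans to the C5 hydroxyl) | CC1=CC[C@]2(O)[C@H](C(=O)OC)CC[C@]2(C)CC1 | intermediate
14 | methyl (3S,3aS,8aR)-3a-hydroxy-6,8a-dimethyl-1,2,3,3a,4,7,8,8a-octahydroazulene-3-carboxylate (ester cis to the C5 hydroxyl) | CC1=CC[C@]2(O)[C@@H](C(=O)OC)CC[C@]2(C)CC1 | intermediate
15 | (3S,3aS,8aR)-3a-hydroxy-N-methoxy-N,6,8a-trimethyl-1,2,3,3a,4,7,8,8a-octahydroazulene-3-carboxamide | CC1=CC[C@]2(O)[C@@H](C(=O)N(C)OC)CC[C@]2(C)CC1 | intermediate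
16 | 1-[(3S,3aS,8aR)-3a-hydroxy-6,8a-dimethyl-1,2,3,3a,4,7,8,8a-octahydroazulen-3-yl]ethan-1-one | CC1=CC[C@]2(O)[C@@H](C(C)=O)CC[C@]2(C)CC1 | intermediate
17 | (3R,3aS,8aR)-6,8a-dimethyl-3-(prop-1-en-2-yl)-2,3,4,7,8,8a-hexahydro-1H-azulen-3a-ol | CC1=CC[C@]2(O)[C@@H](C(C)=C)CC[C@]2(C)CC1 | intermediate
18 | (3R,3aS,8aR)-6,8a-dimethyl-3-(propan-2-yl)-2,3,4,7,8,8a-hexahydro-1H-azulen-3a-ol | CC1=CC[C@]2(O)[C@@H](C(C)C)CC[C@]2(C)CC1 | intermediate
19 | [(3R,3aS,8aS)-3a-hydroxy-6,8a-dimethyl-3-(propan-2-yl)decahydroazulen-5-yl]borane (idealised monoalkylborane, C7/C8 diastereomer mixture) | CC1C(B)C[C@]2(O)[C@@H](C(C)C)CC[C@]2(C)CC1 | intermediate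
20 | (3R,3aS,8aS)-6,8a-dimethyl-3-(propan-2-yl)decahydroazulene-3a,5-diol (C7/C8 diastereomer mixture) | CC1C(O)C[C@]2(O)[C@@H](C(C)C)CC[C@]2(C)CC1 | intermediate
21 | (3R,3aS,8aR)-3a-hydroxy-6,8a-dimethyl-3-(propan-2-yl)octahydroazulen-5(1H)-one (C8 epimer mixture) | CC1C(=O)C[C@]2(O)[C@@H](C(C)C)CC[C@]2(C)CC1 | intermediate
22 | (3R,3aS,8aR)-3a-hydroxy-6,8a-dimethyl-3-(propan-2-yl)-2,3,3a,4,8,8a-hexahydroazulen-5(1H)-one | O=C1C[C@]2(O)[C@@H](C(C)C)CC[C@]2(C)CC=C1C | intermediate
23 | (3R,3aS,5R,8aR)-6,8a-dimethyl-3-(propan-2-yl)-2,3,4,5,8,8a-hexahydro-1H-azulene-3a,5-diol | O[C@@H]1C[C@]2(O)[C@@H](C(C)C)CC[C@]2(C)CC=C1C | intermediate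
24 | 3,4-dimethoxybenzoyl chloride | COc1ccc(C(=O)Cl)cc1OC | starting material
25 | (3R,3aS,5R,8aR)-3a-hydroxy-6,8a-dimethyl-3-(propan-2-yl)-1,2,3,3a,4,5,8,8a-octahydroazulen-5-yl 3,4-dimethoxybenzoate | COc1ccc(C(=O)O[C@@H]2C[C@]3(O)[C@@H](C(C)C)CC[C@]3(C)CC=C2C)cc1OC | target

**Step count**

Total: 17 steps. Longest linear sequence: 14 steps (steps 1–3 and 7–17 from 4-methylanisole; the diazo branch, steps 4–6 and 7–17, is equally long).

**Steps most likely to fail, with fallbacks**

Step 7. The carbenoid may insert into the doubly allylic C–H bonds at C6 instead of being attacked at its terminus, attack at the carbenoid carbon may lead to cyclopropanation, silyl transfer in the zwitterion may outrun ring closure, and the remote chiral ligands may select the enol ether face poorly. The fallback builds the cyclopentane in the reverse order with known reactions, setting out from 6. Palladium-catalysed enantioselective decarboxylative allylation of the silyl enol ether (Pd2(dba)3, zerovalent palladium, (S)-t-Bu-PHOX, diallyl carbonate, Bu4N[Ph3SiF2], THF, rt) sets the C1 quaternary centre and gives (2S)-2,5-dimethyl-2-(prop-2-en-1-yl)cyclohept-5-en-1-one F1. Cross-metathesis with methyl acrylate (second-generation Hoveyda–Grubbs catalyst, CH2Cl2, 40 °C) gives methyl (2E)-4-[(1S)-1,5-dimethyl-2-oxocyclohept-4-en-1-yl]but-2-enoate F2. Copper hydride reductive aldol cyclisation ([(Ph3P)CuH]6, toluene, −40 → 0 °C) then forms C4–C5 through a chelated copper enolate, which places the ester cis to the new hydroxyl and the hydroxyl cis to the C1 methyl. The sequence comes back to the route at 14, so steps 8 and 9 are not needed.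

Step 9. Under methoxide the tertiary β-hydroxy ester may open by retro-aldol cleavage of C4–C5, or the thermodynamic preference for the cis ester may be too small to give a clean epimerisation. The fallback sets C4 kinetically on the silyl ether instead, setting out from 11. Nickel boride conjugate reduction (NaBH4, NiCl2·6H2O, MeOH, 0 °C) should deliver hydrogen to the face of C3=C4 opposite the bulky tertiary silyl ether and give methyl (3S,3aS,8aR)-3a-[(tert-butyldimethylsilyl)oxy]-6,8a-dimethyl-1,2,3,3a,4,7,8,8a-octahydroazulene-3-carboxylate F3, in which no retro-aldol is possible. Fluoride desilylation (Bu4NF, THF) then returns to the route at 14.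

Step 2. Only the adduct epimer with chlorine syn to the six-membered ring can open in the required disrotatory sense, the carbenoid may also add to the second double bond, and the skipped dienone may drift into conjugation during solvolysis. The fallback uses a dihalocarbene, whose adduct always carries a halogen in the reactive position, setting out from 2. Dibromocarbene addition (CHBr3, KOt-Bu, pentane, 0 °C) gives 7,7-dibromo-1-methoxy-4-methylbicyclo[4.1.0]hept-3-ene F4. Silver-assisted opening (AgNO3, aqueous acetone, rt) gives 2-bromo-5-methylcyclohepta-2,5-dien-1-one F5. Stille coupling under neutral conditions (Me4Sn, Pd(PPh3)4, CuI, DMF, 60 °C) installs the C2 methyl group and returns to the route at 5.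

**Further compounds**

F1 | step 7 | (2S)-2,5-dimethyl-2-(prop-2-en-1-yl)cyclohept-5-en-1-one | C=CC[C@]1(C)CCC(C)=CCC1=O
F2 | step 7 | methyl (2E)-4-[(1S)-1,5-dimethyl-2-oxocyclohept-4-en-1-yl]but-2-enoate | COC(=O)/C=C/C[C@]1(C)CCC(C)=CCC1=O
F3 | step 9 | methyl (3S,3aS,8aR)-3a-[(tert-butyldimethylsilyl)oxy]-6,8a-dimethyl-1,2,3,3a,4,7,8,8a-octahydroazulene-3-carboxylate | CC1=CC[C@]2(O[Si](C)(C)C(C)(C)C)[C@@H](C(=O)OC)CC[C@]2(C)CC1
F4 | step 2 | 7,7-dibromo-1-methoxy-4-methylbicyclo[4.1.0]hept-3-ene | COC12CC=C(C)CC1C2(Br)Br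
F5 | step 2 | 2-bromo-5-methylcyclohepta-2,5-dien-1-one | CC1=CCC(=O)C(Br)=CC1
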